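# Proposed synthesis of CNP0256710.1 (compound 40) by trivalent-iodine ring contraction of a dehydroabietane

## The problem

Compound 40 joins two C20 diterpene units. The labdane half (primed numbers) is a trans-decalin with four stereocentres (C4', C5', C9', C10'), an exocyclic C8'=C17' alkene, a hindered tertiary acid (C18') and a (12'E) trisubstituted alkene. Its C14' and C15' form the two-carbon bridge of a bicyclo[3.2.1]octene built on ring C of the abietane half: C13 and C8 are quaternary bridgeheads, C14 is the one-carbon keto bridge and C12(=O)–C11(OH)=C9 is a diosphenol. Ring B of the abietane half is a cyclopentane in which C7 links C5 to C8 and carries the formyl carbon C6 on the α face, cis to C15' on C8 and trans to C4.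

Of the ten stereocentres, six (C4', C5', C9', C10', C5, C10) are those of the common resin acids and can be bought. C7 can be set under the influence of C5 and C10. C13, C14' and C8 lie far from all of these and need their own control element; once C13 is fixed, the bridge leaves C8 no choice.

Several functions are fragile. The aldehyde is epimerisable at C7, and at the quinone oxidation level H7 is vinylogously acidic. The exocyclic alkene isomerises in strong acid and reacts with boranes and ozone. The non-enolisable C12–C13–C14 diketone can undergo retro-Claisen opening with hydroxide or alkoxide. The acid must be unmasked without strong acid or base.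

The feature that opens the route is the cyclopentane ring B. A ring carbon bonded to C5 and to arene carbon C8, bearing one exocyclic oxidised carbon, is what an oxidative 1,2-aryl shift leaves behind when it acts on the C6=C7 styrene of a 6,7-dehydroabietane such as 10.

## Retrosynthesis

**Unmasking (40 ⇒ 38).** No skeletal bond is cut. The aldehyde is carried as the dimethyl acetal that the key step delivers, and the acid as a 2-(trimethylsilyl)ethyl ester, giving 38. A methyl ester at this neopentyl position would need forcing nucleophiles that the diosphenol and the bridged diketone would not tolerate. The forward step needs fluoride and then dilute acid, with no epimerisation at C7 and no alkene migration.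

**C8–C15' (38 ⇒ 37).** Cutting the bond between bridgehead C8 and the methylene C15' opens the bicycle to the monocyclic ene-trione 37 with an iodomethyl group on C14'. This cut is preferred over disconnecting both bridge bonds at once, which would ask two hindered partners to form two quaternary centres intermolecularly with only substrate facial bias. The forward reaction is a 5-exo-trig radical closure. The anionic alternative would be a 5-(enolendo)-exo-tet alkylation and would give O-alkylation instead. The closure must attack C8, not C9, and iodine abstraction must outrun reduction of the ene-trione.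

**C13–C14' (37 ⇒ 35 ⇒ 34).** Iodide 37 comes from silyl ether 35. The C13–C14' bond of 35 is cut by a retro-Claisen transform to quinonyl allyl ether 34. This removes both the quaternary C13 and the C14' stereocentre and replaces them by one carbinol stereocentre (C12') and one alkene geometry (13'Z). The forward [3,3] shift must go through a single chair.

**O12–C12' (34 ⇒ 16 + 33).** The ether bond divides the molecule into hydroxyquinone 16 and allylic alcohol 33, two halves of similar size. A Mitsunobu reaction is asked to alkylate O12 with clean inversion and without SN2' leakage.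

**C12'–C13' (33 ⇒ 25 + 29).** Alcohol 33 is cut between the carbinol carbon and the alkene into aldehyde 25 and the four-carbon (Z)-iodoalkene 29, which comes from but-2-yn-1-ol 26 by anti-hydroalumination. Because the addition cannot control C12', the adduct 31 is oxidised to enone 32 and reduced under catalyst control.

**Labdane aldehyde (25 ⇒ 22 ⇒ 20 ⇒ 18 ⇒ 17).** The decalin of 25, with all four stereocentres and the C18' carboxyl, is that of abietic acid 17. Ring C is cut at C13–C14 (18 to 20), the resulting enal is transposed to the exocyclic alkene (20 to 22), and the isopropyl ketone chain is shortened at C12'–C13 (22 to 25 via 24). This degradation is preferred over building the decalin because no stereocentre has to be made.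

**Ring C oxidation (16 ⇒ 12 ⇒ 11).** The hydroxyquinone is traced to phenol 12 and its methyl ether 11. The forward steps must add oxygen at C11 and C14 without acid, which would open the acetal.

**Key disconnection (11 ⇒ 10).** The C7–C8 bond of 11 is cut by reversing a 1,2-aryl shift, which restores the six-membered ring B of styrene 10. This is preferred over assembling the cyclopentane from smaller pieces because 10 already holds C5, C10 and every carbon of the abietane half. The forward step must give aryl migration rather than simple addition, on the α face.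

**Styrene 10 (10 ⇒ 9 ⇒ 7 ⇒ 6 ⇒ 5 ⇒ 3 ⇒ 2 ⇒ 1).** The C6=C7 alkene comes from dehydrogenation of 9. The C12 oxygen comes from acylation and Baeyer–Villiger oxidation (5 to 6 to 7). The gem-dimethyl group comes from deoxygenation of C18 of dehydroabietic acid 1 (via 2 and 3).

## Roads not taken

**Alternative 1:** The labdane decalin would be cut at C4'–C5' and C9'–C10' and made by a cation–olefin bicyclisation. MeAlCl2 would open an enantioenriched epoxide, and an allylsilane would terminate the cascade to give A1 with the exocyclic alkene in place.
- Merits: two rings, four stereocentres and the alkene regiochemistry arise in one step from an acyclic chain. Either enantiomer and analogues are accessible. It does not depend on the purity of a natural resin acid. In these respects it is better than the chosen plan.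
- Weak points: A1 carries a C3' hydroxyl that the target lacks. C18' is at the alcohol level. The side chain stops at C11'. The epoxide enantiopurity and the allylsilane geometry must be secured first.
- Comparison: the disconnection addresses only the easier half of 40. The chosen plan obtains the same decalin, with absolute configuration and the C18' carboxyl, in five steps (11 to 15) from abietic acid.

**Alternative 2:** The cuts are C8–C9 and C12–C13. Triethylamine in trifluoroethanol would turn a chloromethyl ketone into an oxyallyl cation, which adds intramolecularly across a 5,5-dimethoxycyclopentadiene to give A2.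
- Merits: ring B, the bridged seven-membered ring and both quaternary bridgeheads form in one step. No single step of the chosen plan creates that much complexity.
- Weak points: the tethered, fully substituted cyclopentadiene is long to make and prone to 1,5-shifts and dimerisation. Facial and endo/exo selectivity relative to C5, C7 and C10 are open. A2 still needs oxidation at C12, conversion to the diosphenol, ketal hydrolysis, reduction of the bridge alkene with control of C14', and attachment of the whole labdane chain through a neopentyl-type carbon.
- Comparison: the chosen plan reaches the same bridgeheads in two intramolecular steps (22 and 24) whose configuration is relayed from a carbinol set by a catalyst. It pays with a longer sequence and a redox-sensitive ene-trione.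

**Alternative 3:** Ring C would be cut and rebuilt from a squarate. Thermolysis of a 4-hydroxy-4-hydrindenylcyclobutenone gives a dienylketene whose 6π closure and tautomerisation deliver hydroquinone A3.
- Merits: all three ring C oxygens and the isopropyl group arrive regiodefined, with O12 already differentiated. Oxidation to the quinone would then be trivial. Here it is clearly better than the chosen plan, which must add O11 and O14 late by a quinone relay (step 10).
- Weak points: the ring B-contracted hydrindene partner, with C5, C7 and the quaternary C10, would have to be made enantioselectively from scratch. A3 still needs C6 oxidation and ether cleavage.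
- Comparison: the chosen plan takes the carbon skeleton with C5 and C10 from dehydroabietic acid and sets C7 in the ring contraction.

Key step: step 8

Remark on numbering:
- Abietane-half atoms are unprimed. From 11 on they follow the 5(6→7)abeo numbering of 40 (ring carbon C7, exocyclic C6); compounds 1 to 10 keep ordinary abietane numbers.
- Labdane-half atoms are primed. Compounds 17 to 21 are named with abietane numbers, under which abietane C14 becomes labdane C17'.

## Route

Step 1
Reactants: 1 dehydroabietic acid
Product: 2 dehydroabietinol
Conditions: LiAlH4, THF, reflux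
Reagents that add atoms: none
Why: Hydride reduction of a carboxylic acid by LiAlH4 is routine for the hindered C18 carboxyl of resin acids; no stereocentre is involved.

Step 2
Reactants: 2 dehydroabietinol
Product: 3 dehydroabietinal
Conditions: 1,1,1-triacetoxy-1,1-dihydro-1,2-benziodoxol-3(1H)-one (DMP), CH2Cl2, rt
Reagents that add atoms: none
Why: Dess–Martin oxidation stops cleanly at the neopentyl aldehyde, which has no α-hydrogen and can neither enolise nor epimerise.

Step 3
Reactants: 3 dehydroabietinal
Product: 5 abieta-8,11,13-triene, via hydrazone 4 (not isolated)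
Conditions: N2H4·H2O, KOH, diethylene glycol, 130 °C then 200 °C
Reagents that add atoms: none
Why: Wolff–Kishner reduction in its one-pot high-temperature form turns the non-enolisable aldehyde into the C18 methyl group through hydrazone 4; C4 ceases to be a stereocentre and C5 and C10 are untouched.

Step 4
Reactants: 5 abieta-8,11,13-triene
Product: 6 12-acetylabieta-8,11,13-triene
Conditions: AcCl, AlCl3, CH2Cl2, 0 °C to rt
Reagents that add atoms: acetyl chloride, CC(=O)Cl
Why: Friedel–Crafts acylation goes to C12, the ring position ortho to isopropyl that is not wedged between two substituents (C11 is screened by the C1/C20 region, C14 by isopropyl and C7); the minor C14 isomer expected is removed here.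

Step 5
Reactants: 6 12-acetylabieta-8,11,13-triene
Product: 7 12-acetoxyabieta-8,11,13-triene
Conditions: 3-chloroperoxybenzoic acid, CF3CO2H (cat.), CH2Cl2, rt
Reagents that add atoms: 3-chloroperoxybenzoic acid, OOC(=O)c1cccc(Cl)c1
Why: Baeyer–Villiger oxidation of an aryl methyl ketone; the electron-rich trialkylated aryl group migrates in preference to methyl and gives the aryl acetate.

Step 6
Reactants: 7 12-acetoxyabieta-8,11,13-triene
Product: 9 ferruginol methyl ether, via potassium ferruginolate 8 (not isolated)
Conditions: KOH, MeI, DMSO, rt
Reagents that add atoms: iodomethane, CI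
Why: Hydroxide cleaves the aryl acetate and phenoxide 8 is O-methylated in the same flask (Williamson ether synthesis); the methyl ether survives the oxidants of steps 7 and 8 and makes ring C a good migrating group.

Step 7
Reactants: 9 ferruginol methyl ether
Product: 10 6,7-dehydroferruginol methyl ether
Conditions: 2,3-dichloro-5,6-dicyano-1,4-benzoquinone (DDQ), dioxane, reflux
Reagents that add atoms: none
Why: Benzylic dehydrogenation by DDQ: hydride is taken from C7, whose cation is stabilised by the para methoxy group at C12, and loss of H6 gives the styrene; ring B cannot aromatise because C10 is quaternary.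

Step 8
Reactants: 10 6,7-dehydroferruginol methyl ether
Product: 11 12-methoxy-5(6→7)abeo-abieta-8,11,13-trien-6-al dimethyl acetal (acetal carbon on C7, α face)
Conditions: PhI(OH)OTs, MeOH, 0 °C to rt
Reagents that add atoms: methanol, CO
Why: The trivalent iodine reagent ionises in methanol and its electrophilic iodine adds to C6 of the styrene (numbering of 10) from the α face, because the β face is screened by the axial C19 and C20 methyl groups, while methanol captures the para-methoxy-stabilised benzylic cation at C7. In the rigid half-chair the 6α carbon–iodine bond is equatorial and therefore antiperiplanar to the C7–C8 ring bond, so arene carbon C8 migrates from C7 to C6 through a phenonium-like three-membered transition state as iodobenzene leaves, and the oxocarbenium ion left at the old C7 is trapped by methanol as the dimethyl acetal. The closest known reaction type is the oxidative ring contraction of 1,2-dihydronaphthalenes to indane-1-carbaldehyde acetals with trivalent iodine reagents, a semipinacol-type 1,2-aryl shift. Ring B closes by ring contraction, that is by a 1,2-shift (ipso attack of the arene on C6, then opening of the bridged arenium ion), and not by an end-to-end cyclisation; the bond made is C8–C6 of 10, which is C7–C8 of 11 and 40, the old C6 becoming ring carbon C7 and the old C7 the exocyclic carbon C6. The one new stereocentre is set by the substrate: the shift inverts the iodinated carbon, so α iodination puts the acetal carbon on the α face, cis to H5 and trans to C4, which is also the less crowded arrangement. The step needs aryl migration to beat direct methanolysis of the carbon–iodine bond and hydride shift; the methoxy group para to C8, the antiperiplanar alignment and the hindered, neopentyl-like character of C6 toward SN2 attack secure this. C5 and C10 are spectators.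

Step 9
Reactants: 11 12-methoxy-5(6→7)abeo-abieta-8,11,13-trien-6-al dimethyl acetal
Product: 12 12-hydroxy-5(6→7)abeo-abieta-8,11,13-trien-6-al dimethyl acetal (phenol)
Conditions: NaSEt, DMF, 140 °C
Reagents that add atoms: none
Why: Nucleophilic demethylation of the aryl methyl ether by ethanethiolate (SN2 at the methyl carbon); the basic medium leaves the dimethyl acetal and the C7 configuration untouched.

Step 10
Reactants: 12 12-hydroxy-5(6→7)abeo-abieta-8,11,13-trien-6-al dimethyl acetal
Product: 16 12-hydroxy-5(6→7)abeo-abieta-8,12-diene-11,14-dione 6-dimethyl acetal (hydroxyquinone acetal), via o-quinone 13 (not isolated), via thioether catechol 14 (not isolated), via thioether o-quinone 15 (not isolated)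
Conditions: 2-iodoxybenzoic acid (IBX), CHCl3, rt; C6F5SH, rt; then NaOH (1 M aq), MeOH, air, 0 °C to rt; NaH2PO4 quench
Reagents that add atoms: 2-iodoxybenzoic acid, O=C1OI(=O)(O)c2ccccc12; sodium hydroxide, [Na+].[OH-]
Why: IBX oxygenates the only free ortho position (C11) to give o-quinone 13; the thiol adds in conjugate fashion at C14, the one unsubstituted ring carbon; air reoxidises catechol 14 in base to 15; hydroxide displaces the thiolate by addition–elimination and the 14-hydroxy-11,12-quinone tautomerises to the 12-hydroxy-11,14-quinone. This phenol to hydroxy-p-quinone relay is known for ring B-contracted abietane phenols, and the product sits in base as its anion, which resists deprotonation at C7.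

Step 11
Reactants: 17 abietic acid
Product: 18 2-(trimethylsilyl)ethyl abietate
Conditions: Me3SiCH2CH2OH, N-(3-dimethylaminopropyl)-N'-ethylcarbodiimide hydrochloride, 4-(dimethylamino)pyridine (cat.), CH2Cl2, rt
Reagents that add atoms: 2-(trimethylsilyl)ethanol, C[Si](C)(C)CCO
Why: Carbodiimide esterification with acyl-transfer catalysis (Steglich esterification); the ester has no α-hydrogen, withstands the oxidants, bases and hydrides that follow and is removed at the end by fluoride.

Step 12
Reactants: 18 2-(trimethylsilyl)ethyl abietate
Product: 20 2-(trimethylsilyl)ethyl 13-oxo-13,14-secoabiet-7-en-14-al-18-oate (keto enal), via 13,14-diol 19 (not isolated)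
Conditions: OsO4 (2 mol %), N-methylmorpholine N-oxide, acetone/H2O, rt; then NaIO4, rt
Reagents that add atoms: osmium tetroxide, O=[Os](=O)(=O)=O (catalytic carrier of both oxygen atoms); N-methylmorpholine N-oxide, C[N+]1([O-])CCOCC1; water, O
Why: OsO4-catalysed syn-dihydroxylation takes the more accessible C13=C14 end of the heteroannular diene and periodate cleaves diol 19 in the same flask (overall a Lemieux–Johnson-type cleavage); the resulting C7=C8 enal is too electron-poor to react further and C9 is untouched.

Step 13
Reactants: 20 2-(trimethylsilyl)ethyl 13-oxo-13,14-secoabiet-7-en-14-al-18-oate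
Product: 22 2-(trimethylsilyl)ethyl 13-oxo-13,14-secoabiet-8(14)-en-18-oate (exocyclic alkene C8'=C17' in labdane numbering), via tosylhydrazone 21 (not isolated)
Conditions: TsNHNH2, THF, rt; then catecholborane, CHCl3, 0 °C; NaOAc·3H2O, 60 °C
Reagents that add atoms: none
Why: Alkene-transposing reduction of an α,β-unsaturated tosylhydrazone (Kabalka modification of the Caglioti reaction): the aldehyde condenses far faster than the hindered isopropyl ketone, catecholborane reduces the C=N bond of 21, acetate triggers loss of sulfinate, and dinitrogen is expelled with 1,5-hydrogen transfer to C7, which moves the double bond to the exocyclic position without touching C9.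

Step 14
Reactants: 22 2-(trimethylsilyl)ethyl 13-oxo-13,14-secoabiet-8(14)-en-18-oate
Product: 24 12'-hydroxy derivative of 22 (α-hydroxy ketone, both C12' epimers), via potassium enolate 23 (not isolated)
Conditions: KN(SiMe3)2, THF, −78 °C; then 2-(phenylsulfonyl)-3-phenyloxaziridine, −78 °C
Reagents that add atoms: 2-(phenylsulfonyl)-3-phenyloxaziridine, O=S(=O)(N1OC1c1ccccc1)c1ccccc1
Why: Kinetic deprotonation by the bulky amide occurs at the methylene C12' and not at the isopropyl methine, and enolate 23 is hydroxylated by the N-sulfonyloxaziridine (Davis oxidation); the carbinol configuration is irrelevant because C12' becomes an aldehyde in step 15.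

Step 15
Reactants: 24 12'-hydroxy ketone
Product: 25 2-(trimethylsilyl)ethyl 12'-oxo-13',14',15',16'-tetranorlabd-8'(17')-en-18'-oate (aldehyde)
Conditions: Pb(OAc)4, MeOH/benzene, 0 °C
Reagents that add atoms: none
Why: Criegee-type cleavage of an α-hydroxy ketone by Pb(OAc)4 in methanol gives the aldehyde from the carbinol carbon and methyl isobutyrate from the acyl carbon; the 1,1-disubstituted alkene is inert at 0 °C and C9' is not α to the new carbonyl.

Step 16
Reactants: 26 but-2-yn-1-ol
Product: 28 (Z)-3-iodobut-2-en-1-ol, via cyclic alkenyl alanate 27 (not isolated)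
Conditions: NaAlH2(OCH2CH2OMe)2, THF, 0 °C to rt; EtOAc; then I2, −78 to 0 °C
Reagents that add atoms: iodine, II
Why: Alkoxide-directed anti-hydroalumination of the propargylic alcohol places aluminium on C3 cis to the CH2O group (alanate 27) and iodinolysis with retention gives the (Z)-iodoalkene, the geometry that will place C15' cis to C12'.

Step 17
Reactants: 28 (Z)-3-iodobut-2-en-1-ol
Product: 29 (Z)-tert-butyl[(3-iodobut-2-en-1-yl)oxy]dimethylsilane
Conditions: tert-butyldimethylsilyl chloride, imidazole, CH2Cl2, rt
Reagents that add atoms: tert-butyldimethylsilyl chloride, CC(C)(C)[Si](C)(C)Cl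
Why: Standard silylation of a primary alcohol; the silyl ether masks O15' until it is exchanged for halogen in step 23.

Step 18
Reactants: 29 (Z)-tert-butyl[(3-iodobut-2-en-1-yl)oxy]dimethylsilane; 25 aldehyde
Product: 31 2-(trimethylsilyl)ethyl (13'Z)-15'-(tert-butyldimethylsilyloxy)-12'-hydroxylabda-8'(17'),13'-dien-18'-oate (both C12' epimers), via alkenyllithium 30 (not isolated)
Conditions: tert-BuLi (2 equiv), Et2O, −78 °C; then 25, −78 °C
Reagents that add atoms: none
Why: Iodine–lithium exchange with retention of alkene geometry gives 30, whose 1,2-addition to the unhindered aldehyde outruns attack on the neopentyl ester at −78 °C; C12' forms without control and both epimers go on to ketone 32.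

Step 19
Reactants: 31 allylic alcohol (C12' epimers)
Product: 32 2-(trimethylsilyl)ethyl (13'Z)-15'-(tert-butyldimethylsilyloxy)-12'-oxolabda-8'(17'),13'-dien-18'-oate (enone)
Conditions: DMP, NaHCO3, CH2Cl2, 0 °C to rt
Reagents that add atoms: none
Why: Dess–Martin oxidation of the allylic alcohol under buffered conditions, which should leave the (Z)-enone geometry and both silicon groups intact.

Step 20
Reactants: 32 enone
Product: 33 2-(trimethylsilyl)ethyl (12'R,13'Z)-15'-(tert-butyldimethylsilyloxy)-12'-hydroxylabda-8'(17'),13'-dien-18'-oate
Conditions: (S)-1-methyl-3,3-diphenyltetrahydro-1H,3H-pyrrolo[1,2-c][1,3,2]oxazaborole [(S)-Me-CBS, 0.2 equiv], catecholborane, toluene, −78 °C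
Reagents that add atoms: none
Why: CBS reduction: with the α-methylalkenyl group as the large substituent and the CH2 group as the small one, the (S)-catalyst is expected to give the (12'R)-alcohol; catecholborane at −78 °C is chosen because it does not hydroborate the exocyclic alkene.

Step 21
Reactants: 33 (12'R)-allylic alcohol; 16 hydroxyquinone acetal
Product: 34 quinonyl allyl ether: O12 of 16 bonded to C12' (12'S) of the labdane unit, with 13'Z alkene, C15' silyl ether, C18' 2-(trimethylsilyl)ethyl ester and C6 dimethyl acetal
Conditions: PPh3, diisopropyl azodicarboxylate, toluene, 0 °C (betaine preformed); then 33 and 16, 0 °C to rt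
Reagents that add atoms: none
Why: Mitsunobu etherification: the hydroxyquinone is a vinylogous carboxylic acid, acidic enough to act as the nucleophile, and displaces the activated C12' oxygen with inversion to give the (12'S)-ether; preforming the betaine keeps free phosphine away from the quinone, and the 1,4-quinone ether at O12 is the expected regioisomer of this ambident anion.

Step 22
Reactants: 34 quinonyl allyl ether
Product: 35 5(6→7)abeo-abiet-8-ene-11,12,14-trione 6-dimethyl acetal with quaternary C13 (isopropyl retained) bonded to C14', which carries H, CH2OSi (C15') and the (12'E) C13'(CH3)=C12'H–C11' labdane chain; C13 and C14' configured as in 40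
Conditions: toluene, 100 °C (sealed tube)
Reagents that add atoms: none
Why: Claisen rearrangement of the allyl ether of a cyclic vinylogous acid to a 2,2-disubstituted 1,3-dicarbonyl compound: in the chair transition state C11' is equatorial (hence the 12'E alkene) and the (Z)-CH2OSi group is axial at C14', while the alternative chair suffers a 1,3-diaxial clash, so the C12' configuration is transferred to C14' and, through the ring face attacked, to the quaternary C13.

Step 23
Reactants: 35 silyl ether trione
Product: 37 15'-iodide of 35 (CH2I on C14'), via bromide 36 (not isolated)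
Conditions: Ph3PBr2, CH2Cl2, 0 °C to rt; then NaI, acetone, 50 °C
Reagents that add atoms: sodium iodide, [Na+].[I-]
Why: Triphenylphosphine dibromide converts the silyl ether directly into bromide 36 (alkoxyphosphonium, then SN2 by bromide) without passing through the free alcohol, which could close onto the trione as a hemiketal; Finkelstein exchange then gives the iodide, wanted because iodine abstraction by tin radicals is orders of magnitude faster than bromine abstraction.

Step 24
Reactants: 37 iodide
Product: 38 C6 dimethyl acetal and C18' 2-(trimethylsilyl)ethyl ester of 40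
Conditions: Bu3SnH (slow addition), azobisisobutyronitrile (cat.), benzene, 80 °C
Reagents that add atoms: none
Why: Tin hydride-mediated radical cyclisation (intramolecular Giese addition): the primary C15' radical closes 5-exo-trig onto C8, the β-carbon of the enone activated by the vicinal C11/C12 dione, and the dione-stabilised C9 radical takes hydrogen to give the diosphenol; the two-atom tether can reach C8 only on the ring face that carries C14', which fixes the C8 configuration.

Step 25
Reactants: 38 acetal ester
Product: 40 CNP0256710.1, via acid acetal 39 (not isolated)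
Conditions: Bu4NF, THF, 0 °C to rt; then HCl (1 M aq), THF, rt
Reagents that add atoms: water, O
Why: Fluoride attacks silicon and the 2-(trimethylsilyl)ethyl ester fragments to ethene and carboxylate 39 without touching the carbonyl groups; brief dilute acid then hydrolyses the dimethyl acetal to the aldehyde, with C7 no longer vinylogously acidic because C8 is now sp3, and with the exocyclic alkene stable under these conditions.

## Compound list

1 | dehydroabietic acid (abieta-8,11,13-trien-18-oic acid; 5α-H, 10β-CH3, 4α-CO2H) | CC(C)c1ccc2c(c1)CC[C@@H]1[C@]2(C)CCC[C@@]1(C)C(=O)O | starting material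
2 | dehydroabietinol (abieta-8,11,13-trien-18-ol) | CC(C)c1ccc2c(c1)CC[C@@H]1[C@]2(C)CCC[C@@]1(C)CO | intermediate
3 | dehydroabietinal (abieta-8,11,13-trien-18-al) | CC(C)c1ccc2c(c1)CC[C@@H]1[C@]2(C)CCC[C@@]1(C)C=O | intermediate
4 | hydrazone of dehydroabietinal | CC(C)c1ccc2c(c1)CC[C@@H]1[C@]2(C)CCC[C@@]1(C)C=NN | intermediate (not isolated)
5 | abieta-8,11,13-triene (5α-H, 10β-CH3) | CC(C)c1ccc2c(c1)CC[C@@H]1[C@]2(C)CCCC1(C)C | intermediate
6 | 12-acetylabieta-8,11,13-triene | CC(C)c1cc2c(cc1C(C)=O)[C@@]1(C)CCCC(C)(C)[C@@H]1CC2 | intermediate
7 | 12-acetoxyabieta-8,11,13-triene (ferruginol acetate) | CC(C)c1cc2c(cc1OC(C)=O)[C@@]1(C)CCCC(C)(C)[C@@H]1CC2 | intermediate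
8 | potassium ferruginolate (potassium abieta-8,11,13-trien-12-olate) | CC(C)c1cc2c(cc1[O-])[C@@]1(C)CCCC(C)(C)[C@@H]1CC2.[K+] | intermediate (not isolated)
9 | ferruginol methyl ether (12-methoxyabieta-8,11,13-triene) | CC(C)c1cc2c(cc1OC)[C@@]1(C)CCCC(C)(C)[C@@H]1CC2 | intermediate
10 | 6,7-dehydroferruginol methyl ether (12-methoxyabieta-6,8,11,13-tetraene) | CC(C)c1cc2c(cc1OC)[C@@]1(C)CCCC(C)(C)[C@@H]1C=C2 | intermediate
11 | 12-methoxy-5(6→7)abeo-abieta-8,11,13-trien-6-al dimethyl acetal (CH(OCH3)2 on C7, α, cis to H5, trans to C4) | CC(C)c1cc2c(cc1OC)[C@@]1(C)CCCC(C)(C)[C@@H]1[C@H]2C(OC)OC | intermediate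
12 | 12-hydroxy-5(6→7)abeo-abieta-8,11,13-trien-6-al dimethyl acetal | CC(C)c1cc2c(cc1O)[C@@]1(C)CCCC(C)(C)[C@@H]1[C@H]2C(OC)OC | intermediate
13 | 5(6→7)abeo-abieta-8,13-diene-11,12-dione 6-dimethyl acetal (o-quinone) | CC(C)C1=CC2=C(C(=O)C1=O)[C@@]1(C)CCCC(C)(C)[C@@H]1[C@H]2C(OC)OC | intermediate (not isolated)
14 | 11,12-dihydroxy-14-(pentafluorophenylthio)-5(6→7)abeo-abieta-8,11,13-trien-6-al dimethyl acetal | CC(C)c1c(Sc2c(F)c(F)c(F)c(F)c2F)c2c(c(O)c1O)[C@@]1(C)CCCC(C)(C)[C@@H]1[C@H]2C(OC)OC | intermediate (not isolated)
15 | 14-(pentafluorophenylthio)-5(6→7)abeo-abieta-8,13-diene-11,12-dione 6-dimethyl acetal | CC(C)C1=C(Sc2c(F)c(F)c(F)c(F)c2F)C2=C(C(=O)C1=O)[C@@]1(C)CCCC(C)(C)[C@@H]1[C@H]2C(OC)OC | intermediate (not isolated)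
16 | 12-hydroxy-5(6→7)abeo-abieta-8,12-diene-11,14-dione 6-dimethyl acetal | OC1=C(C(C)C)C(=O)C2=C(C1=O)[C@@]1(C)CCCC(C)(C)[C@@H]1[C@H]2C(OC)OC | intermediate
17 | abietic acid (abieta-7,13-dien-18-oic acid) | CC(C)C1=CC2=CC[C@@H]3[C@@]([C@H]2CC1)(CCC[C@@]3(C)C(=O)O)C | starting material
18 | 2-(trimethylsilyl)ethyl abietate | CC(C)C1=CC2=CC[C@@H]3[C@@]([C@H]2CC1)(CCC[C@@]3(C)C(=O)OCC[Si](C)(C)C)C | intermediate
19 | 2-(trimethylsilyl)ethyl 13,14-dihydroxyabiet-7-en-18-oate (cis-diol, face not assigned, both centres cleared in the same flask) | CC(C)C1(O)C(O)C2=CC[C@@H]3[C@@]([C@H]2CC1)(CCC[C@@]3(C)C(=O)OCC[Si](C)(C)C)C | intermediate (not isolated)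
20 | 2-(trimethylsilyl)ethyl 13-oxo-13,14-secoabiet-7-en-14-al-18-oate | O=CC1=CC[C@@H]2[C@](C)(CCC[C@@]2(C)C(=O)OCC[Si](C)(C)C)[C@H]1CCC(=O)C(C)C | intermediate
21 | C14 tosylhydrazone of 20 | Cc1ccc(cc1)S(=O)(=O)NN=CC1=CC[C@@H]2[C@](C)(CCC[C@@]2(C)C(=O)OCC[Si](C)(C)C)[C@H]1CCC(=O)C(C)C | intermediate (not isolated)
22 | 2-(trimethylsilyl)ethyl 13-oxo-13,14-secoabiet-8(14)-en-18-oate (exocyclic C8'=C17' alkene, isopropyl ketone side chain) | C=C1CC[C@@H]2[C@](C)(CCC[C@@]2(C)C(=O)OCC[Si](C)(C)C)[C@H]1CCC(=O)C(C)C | intermediate
23 | potassium C12' enolate of 22 | C=C1CC[C@@H]2[C@](C)(CCC[C@@]2(C)C(=O)OCC[Si](C)(C)C)[C@H]1CC=C([O-])C(C)C.[K+] | intermediate (not isolated)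
24 | 12'-hydroxy derivative of 22 (both C12' epimers) | C=C1CC[C@@H]2[C@](C)(CCC[C@@]2(C)C(=O)OCC[Si](C)(C)C)[C@H]1CC(O)C(=O)C(C)C | intermediate
25 | 2-(trimethylsilyl)ethyl 12'-oxo-13',14',15',16'-tetranorlabd-8'(17')-en-18'-oate | C=C1CC[C@@H]2[C@](C)(CCC[C@@]2(C)C(=O)OCC[Si](C)(C)C)[C@H]1CC=O | intermediate
26 | but-2-yn-1-ol | CC#CCO | starting material
27 | sodium cyclic alkenyl alanate (2,2-bis(2-methoxyethoxy)-3-methyl-2,5-dihydro-1,2-oxaluminol-2-uide) | CC1=CCO[Al-]1(OCCOC)OCCOC.[Na+] | intermediate (not isolated)
28 | (Z)-3-iodobut-2-en-1-ol | C/C(I)=C/CO | intermediate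
29 | (Z)-tert-butyl[(3-iodobut-2-en-1-yl)oxy]dimethylsilane | C/C(I)=C/CO[Si](C)(C)C(C)(C)C | intermediate
30 | (E)-[4-(tert-butyldimethylsilyloxy)but-2-en-2-yl]lithium | C/C([Li])=C/CO[Si](C)(C)C(C)(C)C | intermediate (not isolated)
31 | 2-(trimethylsilyl)ethyl (13'Z)-15'-(tert-butyldimethylsilyloxy)-12'-hydroxylabda-8'(17'),13'-dien-18'-oate, C12' epimers | C=C1CC[C@@H]2[C@](C)(CCC[C@@]2(C)C(=O)OCC[Si](C)(C)C)[C@H]1CC(O)/C(C)=C\CO[Si](C)(C)C(C)(C)C | intermediate
32 | 2-(trimethylsilyl)ethyl (13'Z)-15'-(tert-butyldimethylsilyloxy)-12'-oxolabda-8'(17'),13'-dien-18'-oate | C=C1CC[C@@H]2[C@](C)(CCC[C@@]2(C)C(=O)OCC[Si](C)(C)C)[C@H]1CC(=O)/C(C)=C\CO[Si](C)(C)C(C)(C)C | intermediate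
33 | 2-(trimethylsilyl)ethyl (12'R,13'Z)-15'-(tert-butyldimethylsilyloxy)-12'-hydroxylabda-8'(17'),13'-dien-18'-oate | C=C1CC[C@@H]2[C@](C)(CCC[C@@]2(C)C(=O)OCC[Si](C)(C)C)[C@H]1C[C@@H](O)/C(C)=C\CO[Si](C)(C)C(C)(C)C | intermediate
34 | quinonyl allyl ether: O12 of 16 bonded to C12' (12'S) of the (13'Z)-labdadienyl unit of 33 | C=C1CC[C@@H]2[C@](C)(CCC[C@@]2(C)C(=O)OCC[Si](C)(C)C)[C@H]1C[C@H](OC1=C(C(C)C)C(=O)C2=C(C1=O)[C@@]1(C)CCCC(C)(C)[C@@H]1[C@H]2C(OC)OC)/C(C)=C\CO[Si](C)(C)C(C)(C)C | intermediate
35 | C13-allylated 5(6→7)abeo-abiet-8-ene-11,12,14-trione 6-dimethyl acetal (C13–C14' bond, C15' silyl ether, 12'E alkene; C13 and C14' as in 40) | C=C1CC[C@@H]2[C@](C)(CCC[C@@]2(C)C(=O)OCC[Si](C)(C)C)[C@H]1C/C=C(\C)[C@H](CO[Si](C)(C)C(C)(C)C)[C@]1(C(C)C)C(=O)C2=C(C(=O)C1=O)[C@@]1(C)CCCC(C)(C)[C@@H]1[C@H]2C(OC)OC | intermediate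
36 | 15'-bromide corresponding to 35 | C=C1CC[C@@H]2[C@](C)(CCC[C@@]2(C)C(=O)OCC[Si](C)(C)C)[C@H]1C/C=C(\C)[C@H](CBr)[C@]1(C(C)C)C(=O)C2=C(C(=O)C1=O)[C@@]1(C)CCCC(C)(C)[C@@H]1[C@H]2C(OC)OC | intermediate (not isolated)
37 | 15'-iodide corresponding to 35 | C=C1CC[C@@H]2[C@](C)(CCC[C@@]2(C)C(=O)OCC[Si](C)(C)C)[C@H]1C/C=C(\C)[C@H](CI)[C@]1(C(C)C)C(=O)C2=C(C(=O)C1=O)[C@@]1(C)CCCC(C)(C)[C@@H]1[C@H]2C(OC)OC | intermediate
38 | C6 dimethyl acetal, C18' 2-(trimethylsilyl)ethyl ester of 40 | C=C1CC[C@@H]2[C@](C)(CCC[C@@]2(C)C(=O)OCC[Si](C)(C)C)[C@H]1C/C=C(\C)[C@@H]1C[C@@]23C(=O)[C@]1(C(C)C)C(=O)C(O)=C2[C@@]1(C)CCCC(C)(C)[C@@H]1[C@H]3C(OC)OC | intermediate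
39 | C6 dimethyl acetal of 40 (free acid) | C=C1CC[C@@H]2[C@](C)(CCC[C@@]2(C)C(=O)O)[C@H]1C/C=C(\C)[C@@H]1C[C@@]23C(=O)[C@]1(C(C)C)C(=O)C(O)=C2[C@@]1(C)CCCC(C)(C)[C@@H]1[C@H]3C(OC)OC | intermediate (not isolated)
40 | CNP0256710.1 | C=C1CC[C@@H]2[C@](C)(CCC[C@@]2(C)C(=O)O)[C@H]1C/C=C(\C)[C@@H]1C[C@@]23C(=O)[C@]1(C(C)C)C(=O)C(O)=C2[C@@]1(C)CCCC(C)(C)[C@@H]1[C@H]3C=O | target

## Step count and risk

Total step count: 25. Longest linear sequence: 15 steps (1 to 10, then 21 to 25, from dehydroabietic acid); the labdane branch runs 13 steps (11 to 15, 18 to 25).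

Least certain steps:

**Step 8 (key step).** The alkyl iodane may be intercepted by methanol before the aryl group shifts, which would give 1,2-dimethoxylation. The electron-rich anisole ring may also be oxidised, or iodine may attack the β face and give the C7 epimer. The cause is that migration, solvolysis and arene oxidation all draw on the same electron-rich styrene. Fallback, from 10 back to 11: do the same bond reorganisation stepwise. N-Bromosuccinimide in methanol should give the 6α-bromo-7β-methoxy ether F1 by anti bromo-etherification. AgBF4 in methanol then pulls off the equatorial bromide, the antiperiplanar aryl group shifts, and the oxocarbenium ion is trapped as acetal 11. Each half of the sequence can then be tuned on an isolable compound.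

**Step 24.** Tin radicals may add to the oxygen atoms of the ene-trione and reduce it before iodine is abstracted. The radical may also close 6-endo at C9, or the homoallylic radical may undergo a 1,2-vinyl shift. The cause is that the acceptor is itself a strong radical trap and both alkene carbons are fully substituted. Fallback, from 25 and 16 back to 38: give up the ether, Claisen and radical line and form both bridge bonds at once. Wittig reaction of 25 with Ph3P=C(CH3)CHO gives (E)-enal F2, and methylenation with Ph3P=CH2 gives triene F3. BF3·OEt2 in CH2Cl2 at low temperature should then promote a perezone-type cationic [5+2] cycloaddition of 16 with the terminal vinyl group of F3 (C15' to C8, C14' to C13), giving 38 directly. Face selectivity would then depend only on the substrate, which is why this is the fallback and not the plan.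

**Step 21.** Stereochemical fidelity may be lost through allylic ionisation or SN2' attack, and alkylation may occur at O14 instead of O12. The cause is a hindered secondary allylic carbinol and an ambident nucleophile. Fallback, from 16 and 32 back to 34: reverse the roles so that the carbinol C–O bond is never broken. Tf2O and 2,6-lutidine convert 16 into quinonyl triflate F4. Reduction of 32 with the (R)-catalyst gives the (12'S)-alcohol F5. Its potassium alkoxide (KN(SiMe3)2, THF, −78 °C) displaces triflate at C12 by addition–elimination, giving 34 with retention at C12' and fixed regiochemistry.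

**Step 10.** Under basic aerobic conditions the quinone intermediates may autoxidise or epimerise at C7, and the acidic thiol may exchange with the acetal. The cause is the vinylogous acidity of H7 once ring C is a quinone. Fallback, from 11 back to 16, skipping step 9: directed ortho-lithiation of 11 (sec-BuLi, TMEDA), borylation with B(OMe)3 and oxidation with H2O2 give the 11-hydroxy-12-methoxy arene F6. Oxidation with (KSO3)2NO at the free para position C14 gives the 12-methoxy-11,14-quinone F7. Mild hydrolysis of this vinylogous ester (aqueous K2CO3, degassed) gives 16. Lithiation at the other free ring position would converge on the same quinone.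

**Step 7.** The benzylic cation may be captured by adventitious water, leading to over-oxidation to the C7 ketone, or conversion may stall in the charge-transfer complex. Fallback, from 9 back to 10: benzylic oxidation with CrO3 in acetic acid gives ketone F8. NaBH4 reduction gives alcohol F9. Dehydration with p-toluenesulfonic acid in hot benzene gives 10.

## Further compounds

F1 | step 8 | 6α-bromo-7β,12-dimethoxyabieta-8,11,13-triene | CC(C)c1cc2c(cc1OC)[C@@]1(C)CCCC(C)(C)[C@@H]1[C@@H](Br)[C@@H]2OC
F2 | step 24 | 2-(trimethylsilyl)ethyl (12'E)-14'-oxo-15'-norlabda-8'(17'),12'-dien-18'-oate (enal) | C=C1CC[C@@H]2[C@](C)(CCC[C@@]2(C)C(=O)OCC[Si](C)(C)C)[C@H]1C/C=C(\C)C=O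
F3 | step 24 | 2-(trimethylsilyl)ethyl (12'E)-labda-8'(17'),12',14'-trien-18'-oate | C=C1CC[C@@H]2[C@](C)(CCC[C@@]2(C)C(=O)OCC[Si](C)(C)C)[C@H]1C/C=C(\C)C=C
F4 | step 21 | 12-(trifluoromethanesulfonyloxy)-5(6→7)abeo-abieta-8,12-diene-11,14-dione 6-dimethyl acetal | FC(F)(F)S(=O)(=O)OC1=C(C(C)C)C(=O)C2=C(C1=O)[C@@]1(C)CCCC(C)(C)[C@@H]1[C@H]2C(OC)OC
F5 | step 21 | 2-(trimethylsilyl)ethyl (12'S,13'Z)-15'-(tert-butyldimethylsilyloxy)-12'-hydroxylabda-8'(17'),13'-dien-18'-oate | C=C1CC[C@@H]2[C@](C)(CCC[C@@]2(C)C(=O)OCC[Si](C)(C)C)[C@H]1C[C@H](O)/C(C)=C\CO[Si](C)(C)C(C)(C)C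
F6 | step 10 | 11-hydroxy-12-methoxy-5(6→7)abeo-abieta-8,11,13-trien-6-al dimethyl acetal | CC(C)c1cc2c(c(O)c1OC)[C@@]1(C)CCCC(C)(C)[C@@H]1[C@H]2C(OC)OC
F7 | step 10 | 12-methoxy-5(6→7)abeo-abieta-8,12-diene-11,14-dione 6-dimethyl acetal | COC1=C(C(C)C)C(=O)C2=C(C1=O)[C@@]1(C)CCCC(C)(C)[C@@H]1[C@H]2C(OC)OC
F8 | step 7 | 12-methoxyabieta-8,11,13-trien-7-one | CC(C)c1cc2c(cc1OC)[C@@]1(C)CCCC(C)(C)[C@@H]1CC2=O
F9 | step 7 | 12-methoxyabieta-8,11,13-trien-7-ol (C7 epimers) | CC(C)c1cc2c(cc1OC)[C@@]1(C)CCCC(C)(C)[C@@H]1CC2O
A1 | alternative 1 | 3-hydroxy-18-silyloxy decalin with exocyclic methylene and C11' pivalate | C=C1CC[C@@H]2[C@](C)(CC[C@H](O)[C@@]2(C)CO[Si](C)(C)C(C)(C)C)[C@H]1COC(=O)C(C)(C)C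
A2 | alternative 2 | tetracyclic (4+3) adduct with the bicyclo[3.2.1]octenone core | O=C1C[C@]2(C(C)C)C(COCc3ccccc3)=C[C@@]4(C2(OC)OC)[C@H]1[C@@]5(C)CCCC(C)(C)[C@@H]5[C@H]4CO[Si](C)(C)C(C)(C)C
A3 | alternative 3 | ring C hydroquinone monoisopropyl ether | Oc1c(C(C)C)c(OC(C)C)c(O)c2c1[C@H](CO[Si](C)(C)C(C)(C)C)[C@H]3C(C)(C)CCC[C@]23C
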